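All runs come from a simulation with made-up constants, noise included.

**Two rates.** If exchange through the achiral form keeps [left-handed substrate] and [right-handed substrate] level, as the north readings of 15 % and 14 % at 1.25 d suggest, partner meets both hands at one concentration. So long as that lasts, the split between the products is the ratio of two capture rates.

in all of them: left-handed substrate 0.010 M; right-handed substrate 0.010 M

| charge | partner | remark | time |
|---|---|---|---|
| north | 1 equiv | run made earlier |  |
| north-east | 4 equiv | run made earlier |  |
| flask | 2.00 equiv |  | 3.0 d |

- north (time / d: left-handed substrate / %, right-handed substrate / %, left-handed product / %): 0.625: 21, 27, 19; 1.25: 15, 14, 28; 2.00: 11, 11, 28; 3.00: 3, 4, 30; 4.00: 2, 4, 28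
- north-east (time / d: left-handed substrate / %, right-handed substrate / %, left-handed product / %): 0.333: 10, 19, 40; 0.833: 3, 6, 48; 1.67: 5, 3, 51; 2.50: 0, 0, 53; 4.00: 0, 1, 52

(scatter of a reading: 1.5 percentage points)

- partner is single-handed; left-handed substrate and right-handed substrate are mirror images of each other, charged as a racemate, each of them at the stated concentration
- the numbers in the tables scatter by 1.5 percentage points (one standard deviation)
- reactions considered so far: partner -> decomposition product; partner + left-handed substrate -> left-handed product; right-handed substrate <-> achiral form; left-handed substrate <-> achiral form; partner + right-handed substrate -> right-handed product; achiral form -> waste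
- an excess is the difference of the two amounts in percent of their sum
- what has gone into achiral form counts as reacted
- an excess is below zero if the other one leads
- the handed part of partner does not stay in what it makes, so the products of the two hands are mirror images too

- part of the left-handed substrate and right-handed substrate charged together that has reacted at 3.0 d
- excess of left-handed product over right-handed product in the product at 3.0 d
- excess of right-handed substrate over left-handed substrate among what is left of the two at 3.0 d

**Reading it.** Right-handed product is not read, so you reckon from the budget. Take the late readings of left-handed product, 29.0 % in north and 52.5 % in north-east, put right-handed product below each by one common factor, and let waste stand for the remainder. If left-handed product over waste grows in step with the equivalents of partner, the two runs read the selectivity factor, left-handed capture rate over right-handed capture rate, as 2.56. This factor less one, over itself plus one, is my excess of left-handed product for the flask, 43.9 %. Left-handed substrate reads lower than right-handed substrate early in both runs, 21 % against 27 % at 0.625 d in north and 10 % against 19 % at 0.333 d in north-east, so I hold this as the high side for the flask.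

**The forecast.** It gives 97 % reacted, an excess of left-handed product of 26 % and an excess of right-handed substrate of 15 %, holding that “selectivity is about 2”, and on the product it differs from my 43.9 %.

**The flask.** It gives 97.4 % reacted, an excess of right-handed substrate of 15.4 % and an excess of left-handed product of 37.3 %, less than the 43.9 % from the factor 2.56, and that product excess stood at 38.7 % at 0.750 d.

    partner → decomposition product (k = 7.40 × 10⁻⁴ /h)
    partner + left-handed substrate → left-handed product (k = 7.04 /M/h)
    right-handed substrate ⇌ achiral form (K = 0.450, k = 0.105 /h)
    left-handed substrate ⇌ achiral form (K = 0.450, k = 0.105 /h)
    partner + right-handed substrate → right-handed product (k = 2.34 /M/h)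
    achiral form → waste (k = 0.113 /h)

Carry the factor 2.56 to a neighbour flask with 0.500 equiv of partner: it again gives 43.9 %, and that neighbour stands at 47.3 %, with its excess of right-handed substrate at 1.25 %.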